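**Strategy.** The 2,3-dimethoxy-1,4-benzoquinone ring is disconnected at C1′–C2′. C2′(=O), C3′(OMe), C4′(OMe) and C5′(=O) are the four ring carbons of dimethyl squarate, and C1′/C6′ are the two carbons of an ethynyl group on chroman C3. One thermal ring expansion of a 4-alkynyl-4-hydroxycyclobutenone therefore closes the quinone ring at its final oxidation level, so no arene-to-quinone oxidation is needed beside the oxidisable 6,8-dimethoxy-7-oxygenated A ring. The precursor is the squarate adduct of (S)-3-ethynyl-6,8-dimethoxy-7-(methoxymethoxy)chroman. Its C3 stereocentre comes from a catalytic desymmetrising O-arylation of a prochiral 2-benzylpropane-1,3-diol built from syringaldehyde and diethyl malonate.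

Key step: step 10

Remark: C3 of the target is read from the SMILES as (S); the same spatial arrangement is (S) in 8, 10 and 12–16 and (R) in aldehyde 9 (CIP priorities only). The sense of induction in step 6 cannot be fixed in advance for this substrate, so the ligand antipode is taken to be the one that a test run against the racemate shows to lead to (S)-8.

**Step 1**
Reactants: 1 syringaldehyde (4-hydroxy-3,5-dimethoxybenzaldehyde)
Product: 2 2-bromo-4-hydroxy-3,5-dimethoxybenzaldehyde
Conditions: Br2 (1.05 equiv), NaOAc, AcOH, rt
Reagents that add atoms: bromine, BrBr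
Why: Electrophilic aromatic bromination; C2 and C6 are the only open positions, are equivalent and are each ortho to one methoxy group and para to the other, and one equivalent of bromine should stop at the monobromide because the first bromine deactivates and crowds the ring.

**Step 2**
Reactants: 2 2-bromo-4-hydroxy-3,5-dimethoxybenzaldehyde
Product: 3 2-bromo-3,5-dimethoxy-4-(methoxymethoxy)benzaldehyde
Conditions: MOMCl, i-Pr2NEt, CH2Cl2, 0 °C to rt
Reagents that add atoms: chloromethyl methyl ether, COCCl
Why: O-Alkylation of the acidic para-formyl phenol (Williamson-type acetal protection); the methoxymethyl ether is inert to hydride, base, organolithium and heat, which is everything it meets before step 11.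

**Step 3**
Reactants: 3 2-bromo-3,5-dimethoxy-4-(methoxymethoxy)benzaldehyde; 4 diethyl malonate
Product: 5 diethyl 2-{[2-bromo-3,5-dimethoxy-4-(methoxymethoxy)phenyl]methylidene}propanedioate
Conditions: piperidine (cat.), AcOH (cat.), toluene, reflux, Dean–Stark
Reagents that add atoms: none
Why: Knoevenagel condensation driven by azeotropic removal of water; it installs the three-carbon diester unit without a labile electron-rich benzyl halide and without any chance of double alkylation of the malonate.

**Step 4**
Reactants: 5 diethyl 2-{[2-bromo-3,5-dimethoxy-4-(methoxymethoxy)phenyl]methylidene}propanedioate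
Product: 6 diethyl 2-{[2-bromo-3,5-dimethoxy-4-(methoxymethoxy)phenyl]methyl}propanedioate
Conditions: NaBH4, EtOH, 0 °C
Reagents that add atoms: none
Why: Conjugate hydride reduction of the doubly activated alkylidene malonate, which is far faster than ester reduction at 0 °C and leaves the aryl bromide untouched.

**Step 5**
Reactants: 6 diethyl 2-{[2-bromo-3,5-dimethoxy-4-(methoxymethoxy)phenyl]methyl}propanedioate
Product: 7 2-{[2-bromo-3,5-dimethoxy-4-(methoxymethoxy)phenyl]methyl}propane-1,3-diol (achiral, prochiral)
Conditions: LiAlH4, THF, 0 °C to rt; Fieser work-up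
Reagents that add atoms: none
Why: Hydride reduction of both esters to the 2-substituted propane-1,3-diol; the electron-rich aryl bromide and the acetal are not reduced at this temperature.

**Step 6**
Reactants: 7 2-{[2-bromo-3,5-dimethoxy-4-(methoxymethoxy)phenyl]methyl}propane-1,3-diol
Product: 8 (S)-[6,8-dimethoxy-7-(methoxymethoxy)chroman-3-yl]methanol
Conditions: Pd(OAc)2 (5 mol %), SDP(O) (spirobiindane phosphine–phosphine oxide ligand, 10 mol %, antipode as in the remark), Cs2CO3, toluene, 80 °C
Reagents that add atoms: none
Why: Enantioselective desymmetrising intramolecular aryl C–O coupling (Buchwald–Hartwig-type etherification), a known way from 2-(2-bromobenzyl)propane-1,3-diols to (chroman-3-yl)methanols; after oxidative addition the chiral ligand sphere should admit only one of the two enantiotopic hydroxymethyl arms to alkoxide binding and reductive elimination, which closes the pyran ring and sets C3.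

**Step 7**
Reactants: 8 (S)-[6,8-dimethoxy-7-(methoxymethoxy)chroman-3-yl]methanol
Product: 9 (R)-6,8-dimethoxy-7-(methoxymethoxy)chroman-3-carbaldehyde
Conditions: Dess–Martin periodinane, CH2Cl2, 0 °C to rt; carried on crude
Reagents that add atoms: none
Why: Dess–Martin oxidation of the primary alcohol under base-free conditions, chosen so that the enolisable β-aryloxy aldehyde is neither epimerised nor opened by β-elimination of the phenoxide.

**Step 8**
Reactants: 9 (R)-6,8-dimethoxy-7-(methoxymethoxy)chroman-3-carbaldehyde
Product: 10 (S)-3-(2,2-dibromovinyl)-6,8-dimethoxy-7-(methoxymethoxy)chroman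
Conditions: CBr4, PPh3, 2,6-lutidine, CH2Cl2, 0 °C
Reagents that add atoms: carbon tetrabromide, BrC(Br)(Br)Br
Why: Ramirez dibromo-olefination (first half of the Corey–Fuchs homologation), a Wittig-type reaction whose ylide is practically non-basic, so the α-stereocentre should be retained, with 2,6-lutidine buffering traces of HBr to protect the acetal.

**Step 9**
Reactants: 10 (S)-3-(2,2-dibromovinyl)-6,8-dimethoxy-7-(methoxymethoxy)chroman; 11 dimethyl squarate (3,4-dimethoxycyclobut-3-ene-1,2-dione)
Product: 13 4-hydroxy-2,3-dimethoxy-4-{[(S)-6,8-dimethoxy-7-(methoxymethoxy)chroman-3-yl]ethynyl}cyclobut-2-en-1-one (both carbinol epimers), via lithium acetylide 12 (not isolated)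
Conditions: n-BuLi (2.0 equiv), THF, −78 °C, 1 h; then transferred onto 11 (1.2 equiv), THF, −78 °C; sat. aq. NH4Cl, −78 °C
Reagents that add atoms: none
Why: Second half of the Corey–Fuchs sequence (bromine–lithium exchange, Fritsch–Buttenberg–Wiechell 1,2-hydrogen shift, deprotonation) should give acetylide 12, which adds 1,2 to one of the two equivalent carbonyl groups of dimethyl squarate, the standard entry to 4-alkynyl-4-hydroxycyclobutenones; the new carbinol centre is formed without control and is erased in step 10.

**Step 10**
Reactants: 13 4-hydroxy-2,3-dimethoxy-4-{[(S)-6,8-dimethoxy-7-(methoxymethoxy)chroman-3-yl]ethynyl}cyclobut-2-en-1-one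
Product: 16 2,3-dimethoxy-5-[(S)-6,8-dimethoxy-7-(methoxymethoxy)chroman-3-yl]cyclohexa-2,5-diene-1,4-dione, via enynyl ketene 14 (not isolated), via ring diradical 15 (not isolated)
Conditions: p-xylene (0.01 M, degassed), reflux (138 °C), Ar
Reagents that add atoms: none
Why: Heat opens the cyclobutenone C1–C4 bond by conrotatory 4π-electrocyclic ring opening, the carbinol OH turning outward so that the alkynyl arm lies cis to the ketene in (Z)-enynyl ketene 14. The ketene carbon (future C2′) then bonds to the alkyne carbon that carries chroman C3 (future C1′) in a 6-endo-dig closure, giving the six-membered ring as aryl σ-radical/phenoxyl diradical 15, and transfer of the hydroxyl hydrogen to the radical carbon (C6′) should deliver quinone 16. This is the thermal ring expansion of 4-alkynyl-4-hydroxycyclobutenones to 1,4-benzoquinones (Moore rearrangement), established for dimethyl squarate adducts of alkyl-substituted alkynes. No stereocentre is created: the carbinol centre is destroyed, so both epimers of 13 converge, and C3 is a spectator because the medium is neutral and base-free. The selectivity needed is six- over five-membered (5-exo-dig, alkylidene-cyclopentenedione) closure, and the secondary-alkyl substituent on the alkyne offers no stabilisation to the exocyclic vinyl radical of the five-ring path, which favours the quinone. The chroman has no hydrogen in a 1,5-relationship to the radical carbon, and high dilution in a degassed solvent that is a poor hydrogen donor should keep intermolecular radical chemistry down.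

**Step 11**
Reactants: 16 2,3-dimethoxy-5-[(S)-6,8-dimethoxy-7-(methoxymethoxy)chroman-3-yl]cyclohexa-2,5-diene-1,4-dione
Product: 17 2-[(S)-7-hydroxy-6,8-dimethoxychroman-3-yl]-5,6-dimethoxycyclohexa-2,5-diene-1,4-dione (CNP0121136.1)
Conditions: TFA, CH2Cl2 (1:10), H2O (5 equiv), 0 °C
Reagents that add atoms: none
Why: Acid-catalysed hydrolysis of the aryl methoxymethyl acetal via the oxocarbenium ion; the acid is non-nucleophilic, so nothing can add to the quinone, and the quinone, its vinylogous-ester methoxy groups and C3 should be indifferent to dilute acid at 0 °C.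

**Compound list**

1 | syringaldehyde (4-hydroxy-3,5-dimethoxybenzaldehyde) | COc1cc(C=O)cc(OC)c1O | starting material
2 | 2-bromo-4-hydroxy-3,5-dimethoxybenzaldehyde | COc1cc(C=O)c(Br)c(OC)c1O | intermediate
3 | 2-bromo-3,5-dimethoxy-4-(methoxymethoxy)benzaldehyde | COCOc1c(OC)cc(C=O)c(Br)c1OC | intermediate
4 | diethyl malonate | CCOC(=O)CC(=O)OCC | starting material
5 | diethyl 2-{[2-bromo-3,5-dimethoxy-4-(methoxymethoxy)phenyl]methylidene}propanedioate | CCOC(=O)C(=Cc1cc(OC)c(OCOC)c(OC)c1Br)C(=O)OCC | intermediate
6 | diethyl 2-{[2-bromo-3,5-dimethoxy-4-(methoxymethoxy)phenyl]methyl}propanedioate | CCOC(=O)C(Cc1cc(OC)c(OCOC)c(OC)c1Br)C(=O)OCC | intermediate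
7 | 2-{[2-bromo-3,5-dimethoxy-4-(methoxymethoxy)phenyl]methyl}propane-1,3-diol | OCC(CO)Cc1cc(OC)c(OCOC)c(OC)c1Br | intermediate
8 | (S)-[6,8-dimethoxy-7-(methoxymethoxy)chroman-3-yl]methanol | OC[C@H]1COc2c(OC)c(OCOC)c(OC)cc2C1 | intermediate
9 | (R)-6,8-dimethoxy-7-(methoxymethoxy)chroman-3-carbaldehyde | O=C[C@H]1COc2c(OC)c(OCOC)c(OC)cc2C1 | intermediate
10 | (S)-3-(2,2-dibromovinyl)-6,8-dimethoxy-7-(methoxymethoxy)chroman | BrC(Br)=C[C@H]1COc2c(OC)c(OCOC)c(OC)cc2C1 | intermediate
11 | dimethyl squarate (3,4-dimethoxycyclobut-3-ene-1,2-dione) | COC1=C(OC)C(=O)C1=O | starting material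
12 | lithium {[(S)-6,8-dimethoxy-7-(methoxymethoxy)chroman-3-yl]ethynyl}ide (lithium acetylide, not isolated) | [Li]C#C[C@H]1COc2c(OC)c(OCOC)c(OC)cc2C1 | intermediate
13 | 4-hydroxy-2,3-dimethoxy-4-{[(S)-6,8-dimethoxy-7-(methoxymethoxy)chroman-3-yl]ethynyl}cyclobut-2-en-1-one (both carbinol epimers) | COC1=C(OC)C(O)(C#C[C@H]2COc3c(OC)c(OCOC)c(OC)cc3C2)C1=O | intermediate
14 | (3Z)-4-hydroxy-2,3-dimethoxy-6-[(S)-6,8-dimethoxy-7-(methoxymethoxy)chroman-3-yl]hexa-1,3-dien-5-yn-1-one (enynyl ketene, not isolated) | O=C=C(OC)/C(OC)=C(/O)C#C[C@H]1COc2c(OC)c(OCOC)c(OC)cc2C1 | intermediate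
15 | 5-hydroxy-3,4-dimethoxy-1-[(S)-6,8-dimethoxy-7-(methoxymethoxy)chroman-3-yl]benzen-6-yl-2-oxyl diradical (not isolated) | COc1c(OC)c([O])c([C@H]2COc3c(OC)c(OCOC)c(OC)cc3C2)[c]c1O | intermediate
16 | 2,3-dimethoxy-5-[(S)-6,8-dimethoxy-7-(methoxymethoxy)chroman-3-yl]cyclohexa-2,5-diene-1,4-dione | COC1=C(OC)C(=O)C([C@H]2COc3c(OC)c(OCOC)c(OC)cc3C2)=CC1=O | intermediate
17 | 2-[(S)-7-hydroxy-6,8-dimethoxychroman-3-yl]-5,6-dimethoxycyclohexa-2,5-diene-1,4-dione (CNP0121136.1) | COC1=C(OC)C(=O)C([C@H]2COc3c(cc(OC)c(O)c3OC)C2)=CC1=O | target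

**Step count and risk**

Total steps: 11. Longest linear sequence: 11 steps (1 to 17); 4 and 11 enter as purchased building blocks.

Steps most likely to fail:

1. Step 10 (key step). The enynyl ketene may close through the proximal alkyne carbon to the five-membered alkylidene-cyclopentenedione, or the diradical may take hydrogen from the surroundings instead of from its own hydroxyl, so that less quinone forms. The fallback replaces the diradical closure by a polar 6π-electrocyclisation of a dienyl ketene and accepts one mild oxidation at the end. It sets out from aldehyde 9. Takai olefination (CrCl2, CHI3, THF, 0 °C) should give (S,E)-3-(2-iodovinyl)-6,8-dimethoxy-7-(methoxymethoxy)chroman F1. Iodine–lithium exchange (t-BuLi, 2 equiv, Et2O, −78 °C) should give the (E)-vinyllithium F2, and addition to 11 at −78 °C the 4-alkenyl-4-hydroxycyclobutenone F3. Heating F3 in toluene at 110 °C (4π opening, 6π closure, tautomerisation) should give 2,3-dimethoxy-5-[(S)-6,8-dimethoxy-7-(methoxymethoxy)chroman-3-yl]benzene-1,4-diol F4. Ag2O in Et2O at rt oxidises only the hydroquinone, the A ring still being a fully alkylated arene, and the route is rejoined at 16.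

2. Step 6. The hindered, electron-rich aryl bromide may couple with insufficient discrimination between the two hydroxymethyl arms, or be diverted into β-hydride elimination and hydrodebromination. The fallback separates stereocontrol from ring closure and sets out from diol 7.
   - Lipase-catalysed monoacetylation (enzyme chosen by screening, vinyl acetate, t-BuOMe, rt) should give (S)-3-[2-bromo-3,5-dimethoxy-4-(methoxymethoxy)phenyl]-2-(hydroxymethyl)propyl acetate F5. Should the enzyme prefer the other arm, the same antipode is taken from lipase hydrolysis of the diacetate.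
   - A base-mediated cyclisation of the monoacetate would racemise it by acyl migration, so the free hydroxyl is silylated first (TBSCl, imidazole, DMF) to (R)-3-[2-bromo-3,5-dimethoxy-4-(methoxymethoxy)phenyl]-2-{[(tert-butyldimethylsilyl)oxy]methyl}propyl acetate F6.
   - Methanolysis of the acetate (K2CO3, MeOH) gives (R)-3-[2-bromo-3,5-dimethoxy-4-(methoxymethoxy)phenyl]-2-{[(tert-butyldimethylsilyl)oxy]methyl}propan-1-ol F7.
   - An achiral intramolecular Ullmann etherification (CuI, 1,10-phenanthroline, Cs2CO3, toluene, 110 °C) closes the ring to (R)-tert-butyl{[6,8-dimethoxy-7-(methoxymethoxy)chroman-3-yl]methoxy}dimethylsilane F8.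
   - TBAF in THF returns the route to 8.

3. Step 9. The carbenoid rearrangement may be incomplete, or residual butyllithium may compete with the acetylide for the squarate, giving butyl adducts and double addition. The fallback makes the alkyne by a different homologation and isolates it, so that the acetylide is formed with exact stoichiometry. It sets out from aldehyde 9. Seyferth–Gilbert homologation with the Ohira–Bestmann reagent (dimethyl (1-diazo-2-oxopropyl)phosphonate, K2CO3, MeOH, 0 °C, short contact time to limit enolisation) should give (S)-3-ethynyl-6,8-dimethoxy-7-(methoxymethoxy)chroman F9. After purification, one equivalent of n-BuLi (THF, −78 °C) converts F9 into acetylide 12, where the route is rejoined and 12 is added to 11 as in step 9.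

**Further compounds**

F1 | step 10 | (S,E)-3-(2-iodovinyl)-6,8-dimethoxy-7-(methoxymethoxy)chroman | I/C=C/[C@H]1COc2c(OC)c(OCOC)c(OC)cc2C1
F2 | step 10 | lithium (E)-2-[(S)-6,8-dimethoxy-7-(methoxymethoxy)chroman-3-yl]ethenide (vinyllithium, not isolated) | [Li]/C=C/[C@H]1COc2c(OC)c(OCOC)c(OC)cc2C1
F3 | step 10 | 4-hydroxy-2,3-dimethoxy-4-{(E)-2-[(S)-6,8-dimethoxy-7-(methoxymethoxy)chroman-3-yl]ethenyl}cyclobut-2-en-1-one (both carbinol epimers) | COC1=C(OC)C(O)(/C=C/[C@H]2COc3c(OC)c(OCOC)c(OC)cc3C2)C1=O
F4 | step 10 | 2,3-dimethoxy-5-[(S)-6,8-dimethoxy-7-(methoxymethoxy)chroman-3-yl]benzene-1,4-diol | COc1c(O)cc([C@H]2COc3c(OC)c(OCOC)c(OC)cc3C2)c(O)c1OC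
F5 | step 6 | (S)-3-[2-bromo-3,5-dimethoxy-4-(methoxymethoxy)phenyl]-2-(hydroxymethyl)propyl acetate | OC[C@H](Cc1cc(OC)c(OCOC)c(OC)c1Br)COC(C)=O
F6 | step 6 | (R)-3-[2-bromo-3,5-dimethoxy-4-(methoxymethoxy)phenyl]-2-{[(tert-butyldimethylsilyl)oxy]methyl}propyl acetate | CC(C)(C)[Si](C)(C)OC[C@H](Cc1cc(OC)c(OCOC)c(OC)c1Br)COC(C)=O
F7 | step 6 | (R)-3-[2-bromo-3,5-dimethoxy-4-(methoxymethoxy)phenyl]-2-{[(tert-butyldimethylsilyl)oxy]methyl}propan-1-ol | CC(C)(C)[Si](C)(C)OC[C@H](Cc1cc(OC)c(OCOC)c(OC)c1Br)CO
F8 | step 6 | (R)-tert-butyl{[6,8-dimethoxy-7-(methoxymethoxy)chroman-3-yl]methoxy}dimethylsilane | CC(C)(C)[Si](C)(C)OC[C@H]1COc2c(OC)c(OCOC)c(OC)cc2C1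
F9 | step 9 | (S)-3-ethynyl-6,8-dimethoxy-7-(methoxymethoxy)chroman | C#C[C@H]1COc2c(OC)c(OCOC)c(OC)cc2C1
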